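**Retrosynthetic overview** (ring locants are those of cyclodeca[b]furan: C4 carries the methacrylate, C6 the tertiary acetate, C7 the ketone, C10=C11 the Z-olefin, C11a the lactone CH)
- The butenolide is unmasked last from a fused furan: C2–H borylation, N-oxide oxidation and γ-protonation create the lactone carbonyl and the C11a–H stereocentre under base-free conditions.
- The ten-membered ring is closed at C11–C11a by Pd-catalysed C–H alkenylation of the furan with a tethered (Z)-alkenyl chloride, whose geometry is fixed beforehand by Negishi anti-carboalumination of but-3-yn-1-ol.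
- The C7 ketone and the C8–C11 chain come from Grignard opening of an α-hydroxy-α-methyl-γ-lactone, itself made by Mukaiyama hydration of an α-methylene lactone (sets C6).
- Key step: that α-methylene lactone comes in one step from symmetric 3,4-bis(hydroxymethyl)furan by a desymmetrising, enantioselective Ir-catalysed 2-(methoxycarbonyl)allylation/lactonisation (sets C4).
- Ring order: furan (bought) → temporary γ-lactone → cyclodecene → butenolide (from the furan).

Assumption: the (S)-SEGPHOS-modified iridium catalyst adds to the Si face of the intermediate aldehyde (giving the 5S lactone); if the sense is opposite, the (R)-ligand is used and nothing else changes.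

**Step 1**
Reactants: 1 3,4-bis(hydroxymethyl)furan (3 equiv, excess recovered); 2 methyl 2-{[(tert-butoxycarbonyl)oxy]methyl}prop-2-enoate
Product: 5 (5S)-5-[4-(hydroxymethyl)furan-3-yl]-3-methylideneoxolan-2-one, via furan aldehyde 3 (not isolated), via hydroxy ester 4 (not isolated)
Conditions: [Ir(cod)Cl]2 (2.5 mol%), (S)-SEGPHOS (5 mol%), 4-cyano-3-nitrobenzoic acid (10 mol%), Cs2CO3 (20 mol%), THF, 60 °C; then TsOH·H2O (cat.), rt
Reagents that add atoms: none
Why: Krische transfer-hydrogenative carbonyl 2-(alkoxycarbonyl)allylation from the alcohol oxidation level: one of the two equivalent CH2OH groups of the C2v diol is dehydrogenated to aldehyde 3, the chiral allyliridium adds to its Si face (sets the S carbinol) and hydroxy ester 4 lactonises, so a single step breaks the symmetry, sets the first stereocentre and installs four skeletal carbons, while excess 1 suppresses double addition.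

**Step 2**
Reactants: 5 (5S)-5-[4-(hydroxymethyl)furan-3-yl]-3-methylideneoxolan-2-one
Product: 7 (3R,5S)-3-hydroxy-5-[4-(hydroxymethyl)furan-3-yl]-3-methyloxolan-2-one, via hydroperoxide 6 (not isolated)
Conditions: Mn(dpm)3 (dpm = dipivaloylmethanate, 10 mol%), PhSiH3, O2 (1 atm), i-PrOH/CH2Cl2, 0 °C; then P(OEt)3
Reagents that add atoms: dioxygen, O=O
Why: Mukaiyama-type hydrogen-atom-transfer hydration: H-atom transfer to the exo-methylene gives the tertiary α-lactonyl radical, which O2 traps on the face anti to the C5 furyl group, and phosphite reduces the hydroperoxide, giving the 3R alcohol trans to the furyl group (the required 1,3-syn diol relationship).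

**Step 3**
Reactants: 8 but-3-yn-1-ol
Product: 11 (3Z)-4-chloro-3-methylbut-3-en-1-ol, via E-alkenylalane 9 (not isolated), via Z-alkenylalane chelate 10 (not isolated)
Conditions: Me3Al (3 equiv), Cp2ZrCl2 (25 mol%), ClCH2CH2Cl, rt; then reflux; then N-chlorosuccinimide, −30 → 0 °C; aq. HCl
Reagents that add atoms: trimethylaluminium, C[Al](C)C; N-chlorosuccinimide, O=C1CCC(=O)N1Cl
Why: Negishi zirconium-catalysed syn-carboalumination followed by alkoxide-chelation-driven isomerisation gives the Z-alkenylalane (net anti-carbometalation), and chlorodealumination with retention places Cl cis to the CH2CH2O chain.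

**Step 4**
Reactants: 11 (3Z)-4-chloro-3-methylbut-3-en-1-ol
Product: 12 (1Z)-4-bromo-1-chloro-2-methylbut-1-ene
Conditions: CBr4, PPh3, CH2Cl2, 0 °C
Reagents that add atoms: carbon tetrabromide, BrC(Br)(Br)Br
Why: Appel bromination of the primary alcohol; the trisubstituted vinyl chloride is inert and keeps its geometry.

**Step 5**
Reactants: 12 (1Z)-4-bromo-1-chloro-2-methylbut-1-ene; 7 (3R,5S)-3-hydroxy-5-[4-(hydroxymethyl)furan-3-yl]-3-methyloxolan-2-one
Product: 14 (1Z,6R,8S)-1-chloro-6,8-dihydroxy-8-[4-(hydroxymethyl)furan-3-yl]-2,6-dimethyloct-1-en-5-one (open form shown; equilibrates with its cyclic hemiketal), via Grignard reagent 13 (not isolated)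
Conditions: 12, Mg, THF, 35 °C; separately 7, t-BuMgCl (2.0 equiv), THF, −78 °C; then add the Grignard solution (1.5 equiv), −78 → −30 °C; aq. NH4Cl
Reagents that add atoms: none
Why: Grignard mono-addition to the lactone: Mg inserts only into the alkyl bromide, and the α-alkoxide-chelated tetrahedral intermediate survives until quench, so the lactone opens to the C5 ketone and frees the secondary carbinol without touching either stereocentre.

**Step 6**
Reactants: 14 (1Z,6R,8S)-1-chloro-6,8-dihydroxy-8-[4-(hydroxymethyl)furan-3-yl]-2,6-dimethyloct-1-en-5-one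
Product: 15 {4-[(1S,3R,7Z)-8-chloro-1,3-dihydroxy-3,7-dimethyl-4-oxooct-7-en-1-yl]furan-3-yl}methyl acetate
Conditions: AcCl (1.05 equiv), 2,4,6-collidine, CH2Cl2, −78 °C
Reagents that add atoms: acetyl chloride, CC(=O)Cl
Why: Chemoselective acylation of the primary furylmethyl alcohol; the secondary hydroxyl (largely tied up as hemiketal) and the tertiary hydroxyl do not react at −78 °C.

**Step 7**
Reactants: 15 {4-[(1S,3R,7Z)-8-chloro-1,3-dihydroxy-3,7-dimethyl-4-oxooct-7-en-1-yl]furan-3-yl}methyl acetate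
Product: 16 [(4S,6R,10Z)-4,6-dihydroxy-6,10-dimethyl-7-oxo-4,5,6,7,8,9-hexahydrocyclodeca[b]furan-3-yl]methyl acetate
Conditions: Pd(OAc)2 (10 mol%), n-BuAd2P (20 mol%), PivOH (30 mol%), K3PO4 (2 equiv), DMA, 110 °C, 0.003 M, syringe-pump addition
Reagents that add atoms: none
Why: Proposed new method: oxidative addition of the alkenyl chloride, pivalate-assisted concerted metalation–deprotonation of the furan α-C–H next to the tether and reductive elimination close the ten-membered ring with retention of the Z geometry; the tether makes the ortho α-position the only one that gives an unstrained ring, the hemiketal form pre-folds the chain, and the closest known chemistry is Pd/pivalate direct arylation and alkenylation of furans and macrocyclising direct arylations.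

**Step 8**
Reactants: 16 [(4S,6R,10Z)-4,6-dihydroxy-6,10-dimethyl-7-oxo-4,5,6,7,8,9-hexahydrocyclodeca[b]furan-3-yl]methyl acetate
Product: 17 (4S,6R,10Z)-3-(acetoxymethyl)-6-hydroxy-6,10-dimethyl-7-oxo-4,5,6,7,8,9-hexahydrocyclodeca[b]furan-4-yl 2-methylprop-2-enoate
Conditions: methacrylic anhydride (1.5 equiv), DMAP (20 mol%), Et3N, CH2Cl2, 0 °C → rt
Reagents that add atoms: methacrylic anhydride, C=C(C)C(=O)OC(=O)C(C)=C
Why: DMAP-catalysed acylation of the secondary alcohol (drawn through the open hydroxy-ketone tautomer); the tertiary α-ketol hydroxyl is too hindered to compete.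

**Step 9**
Reactants: 17 (4S,6R,10Z)-3-(acetoxymethyl)-6-hydroxy-6,10-dimethyl-7-oxo-4,5,6,7,8,9-hexahydrocyclodeca[b]furan-4-yl 2-methylprop-2-enoate
Product: 18 (4S,6R,10Z)-6-acetoxy-3-(acetoxymethyl)-6,10-dimethyl-7-oxo-4,5,6,7,8,9-hexahydrocyclodeca[b]furan-4-yl 2-methylprop-2-enoate
Conditions: Ac2O (5 equiv), DMAP (1 equiv), Et3N, CH2Cl2, 35 °C
Reagents that add atoms: acetic anhydride, CC(=O)OC(C)=O
Why: Forcing DMAP acetylation of the tertiary α-ketol; nucleophilic catalysis is used rather than a Lewis acid so the free furan α-position is not C-acylated, and all base-mediated steps are finished while the ring is still a robust furan.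

**Step 10**
Reactants: 18 (4S,6R,10Z)-6-acetoxy-3-(acetoxymethyl)-6,10-dimethyl-7-oxo-4,5,6,7,8,9-hexahydrocyclodeca[b]furan-4-yl 2-methylprop-2-enoate
Product: 21 (4S,6R,10Z,11aR)-6-acetoxy-3-(acetoxymethyl)-6,10-dimethyl-2,7-dioxo-2,4,5,6,7,8,9,11a-octahydrocyclodeca[b]furan-4-yl 2-methylprop-2-enoate, via furyl boronate 19 (not isolated), via boryloxyfuran 20 (not isolated)
Conditions: [Ir(cod)OMe]2 (3 mol%), 4,4'-di-tert-butyl-2,2'-bipyridine (6 mol%), B2pin2 (1.05 equiv), MTBE, 50 °C; concentrate; N,N-dimethyl-4-toluidine N-oxide (1.2 equiv), CH2Cl2, 0 °C; then AcOH/H2O, −40 → 0 °C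
Reagents that add atoms: N,N-dimethyl-4-toluidine N-oxide, Cc1ccc([N+](C)(C)[O-])cc1 (lactone carbonyl oxygen); bis(pinacolato)diboron, CC1(C)OB(OC1(C)C)B1OC(C)(C)C(C)(C)O1 (boron only in 19 and 20)
Why: Hartwig–Miyaura C–H borylation at the only remaining furan α-C–H, N-oxide oxidation of the C–B bond to the 2-boryloxyfuran and kinetic γ-protonation at C11a break the aromaticity and give the tetrasubstituted conjugated butenolide; the proton is expected to arrive anti to the C4 methacryloyloxy group, placing H-11a cis to H-4 (11aR), and no base is present afterwards to epimerise or isomerise the γ-alkenyl butenolide.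

**Compound list**
1 | 3,4-bis(hydroxymethyl)furan | OCc1cocc1CO | starting material
2 | methyl 2-{[(tert-butoxycarbonyl)oxy]methyl}prop-2-enoate | C=C(COC(=O)OC(C)(C)C)C(=O)OC | starting material
3 | 4-(hydroxymethyl)furan-3-carbaldehyde | O=Cc1cocc1CO | intermediate (not isolated)
4 | methyl (4S)-4-hydroxy-4-[4-(hydroxymethyl)furan-3-yl]-2-methylidenebutanoate | O[C@H](c1cocc1CO)CC(=C)C(=O)OC | intermediate (not isolated)
5 | (5S)-5-[4-(hydroxymethyl)furan-3-yl]-3-methylideneoxolan-2-one | O=C1O[C@H](c2cocc2CO)CC1=C | intermediate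
6 | (3R,5S)-3-hydroperoxy-5-[4-(hydroxymethyl)furan-3-yl]-3-methyloxolan-2-one | O=C1O[C@H](c2cocc2CO)C[C@@]1(C)OO | intermediate (not isolated)
7 | (3R,5S)-3-hydroxy-5-[4-(hydroxymethyl)furan-3-yl]-3-methyloxolan-2-one | O=C1O[C@H](c2cocc2CO)C[C@@]1(C)O | intermediate
8 | but-3-yn-1-ol | C#CCCO | starting material
9 | dimethyl{(1E)-4-[(dimethylalumanyl)oxy]-2-methylbut-1-en-1-yl}alumane | C[Al](C)/C=C(C)/CCO[Al](C)C | intermediate (not isolated)
10 | 2,4-dimethyl-5,6-dihydro-2H-1,2-oxaluminine (cyclic Z-alkenylaluminium alkoxide) | CC1=C[Al](C)OCC1 | intermediate (not isolated)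
11 | (3Z)-4-chloro-3-methylbut-3-en-1-ol | Cl/C=C(C)\CCO | intermediate
12 | (1Z)-4-bromo-1-chloro-2-methylbut-1-ene | Cl/C=C(C)\CCBr | intermediate
13 | [(3Z)-4-chloro-3-methylbut-3-en-1-yl]magnesium bromide | Cl/C=C(C)\CC[Mg]Br | intermediate (not isolated)
14 | (1Z,6R,8S)-1-chloro-6,8-dihydroxy-8-[4-(hydroxymethyl)furan-3-yl]-2,6-dimethyloct-1-en-5-one | O[C@H](c1cocc1CO)C[C@@](C)(O)C(=O)CC/C(C)=C\Cl | intermediate
15 | {4-[(1S,3R,7Z)-8-chloro-1,3-dihydroxy-3,7-dimethyl-4-oxooct-7-en-1-yl]furan-3-yl}methyl acetate | O[C@H](c1cocc1COC(C)=O)C[C@@](C)(O)C(=O)CC/C(C)=C\Cl | intermediate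
16 | [(4S,6R,10Z)-4,6-dihydroxy-6,10-dimethyl-7-oxo-4,5,6,7,8,9-hexahydrocyclodeca[b]furan-3-yl]methyl acetate | O[C@H]1C[C@@](C)(O)C(=O)CC/C(C)=C\c2occ(COC(C)=O)c21 | intermediate
17 | (4S,6R,10Z)-3-(acetoxymethyl)-6-hydroxy-6,10-dimethyl-7-oxo-4,5,6,7,8,9-hexahydrocyclodeca[b]furan-4-yl 2-methylprop-2-enoate | C=C(C)C(=O)O[C@H]1C[C@@](C)(O)C(=O)CC/C(C)=C\c2occ(COC(C)=O)c21 | intermediate
18 | (4S,6R,10Z)-6-acetoxy-3-(acetoxymethyl)-6,10-dimethyl-7-oxo-4,5,6,7,8,9-hexahydrocyclodeca[b]furan-4-yl 2-methylprop-2-enoate | C=C(C)C(=O)O[C@H]1C[C@@](C)(OC(C)=O)C(=O)CC/C(C)=C\c2occ(COC(C)=O)c21 | intermediate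
19 | (4S,6R,10Z)-6-acetoxy-3-(acetoxymethyl)-6,10-dimethyl-7-oxo-2-(4,4,5,5-tetramethyl-1,3,2-dioxaborolan-2-yl)-4,5,6,7,8,9-hexahydrocyclodeca[b]furan-4-yl 2-methylprop-2-enoate | C=C(C)C(=O)O[C@H]1C[C@@](C)(OC(C)=O)C(=O)CC/C(C)=C\c2oc(B3OC(C)(C)C(C)(C)O3)c(COC(C)=O)c21 | intermediate (not isolated)
20 | (4S,6R,10Z)-6-acetoxy-3-(acetoxymethyl)-6,10-dimethyl-7-oxo-2-[(4,4,5,5-tetramethyl-1,3,2-dioxaborolan-2-yl)oxy]-4,5,6,7,8,9-hexahydrocyclodeca[b]furan-4-yl 2-methylprop-2-enoate | C=C(C)C(=O)O[C@H]1C[C@@](C)(OC(C)=O)C(=O)CC/C(C)=C\c2oc(OB3OC(C)(C)C(C)(C)O3)c(COC(C)=O)c21 | intermediate (not isolated)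
21 | (4S,6R,10Z,11aR)-6-acetoxy-3-(acetoxymethyl)-6,10-dimethyl-2,7-dioxo-2,4,5,6,7,8,9,11a-octahydrocyclodeca[b]furan-4-yl 2-methylprop-2-enoate (CNP0115165.2) | C=C(C)C(=O)O[C@H]1C[C@@](C)(OC(C)=O)C(=O)CC/C(C)=C\[C@H]2OC(=O)C(COC(C)=O)=C12 | target

**Totals**
Total step count: 10 (8 in the main line, 2 for the Grignard precursor).
Longest linear sequence: 8 steps (1 → 5 → 7 → 14 → 15 → 16 → 17 → 18 → 21).

**Steps most likely to fail, each with a fallback**

Step 10 (dearomatisation). The 2-oxyfuran could be protonated at the α-carbon or at the far end of the alkenyl group (giving a γ-ylidene butenolide) instead of at C11a, and the facial preference at C11a is a prediction, not a precedent. The fallback sets out from 18 and delivers the C11a hydrogen as hydride instead of as a proton. Sensitised photo-oxygenation of 18 (O2, tetraphenylporphyrin, hν, CH2Cl2, −78 °C; then i-Pr2NEt) gives, through the furan endoperoxide and loss of the only α-hydrogen, (4S,6R,10Z)-6-acetoxy-3-(acetoxymethyl)-11a-hydroxy-6,10-dimethyl-2,7-dioxo-2,4,5,6,7,8,9,11a-octahydrocyclodeca[b]furan-4-yl 2-methylprop-2-enoate F4. Ionic reduction of this hemiketal (Et3SiH, BF3·OEt2, CH2Cl2, −78 °C) then attacks the acyloxocarbenium carbon and comes back to the route at 21. This removes the site-of-protonation problem; the face of attack remains substrate-controlled.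

Step 7 (macrocyclisation). The direct alkenylation may oligomerise or attack the remote α-C–H. The fallback sets out from 15 and replaces C–H activation by a cross-coupling whose site is fixed by ring size. Iridium-catalysed borylation of both furan α-C–H bonds ([Ir(cod)OMe]2, 4,4'-di-tert-butyl-2,2'-bipyridine, B2pin2, 2.2 equiv) gives {4-[(1S,3R,7Z)-8-chloro-1,3-dihydroxy-3,7-dimethyl-4-oxooct-7-en-1-yl]-2,5-bis(4,4,5,5-tetramethyl-1,3,2-dioxaborolan-2-yl)furan-3-yl}methyl acetate F2. Intramolecular Suzuki–Miyaura coupling under high dilution (Pd(OAc)2, SPhos, K3PO4, THF/H2O, 60 °C) can only engage the boronate next to the tether and gives [(4S,6R,10Z)-4,6-dihydroxy-6,10-dimethyl-7-oxo-2-(4,4,5,5-tetramethyl-1,3,2-dioxaborolan-2-yl)-4,5,6,7,8,9-hexahydrocyclodeca[b]furan-3-yl]methyl acetate F3. Protodeboronation (AcOH, wet THF, 50 °C) comes back to the route at 16.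

Step 2 (tertiary alcohol). Radical trapping by O2 may give a poor trans:cis ratio. The fallback sets out from 5 and uses an enolate instead of a radical. Conjugate reduction (NaBH4, MeOH, 0 °C) gives (5S)-5-[4-(hydroxymethyl)furan-3-yl]-3-methyloxolan-2-one F1 as a C3 epimer mixture, which does not matter. Double deprotonation (KN(SiMe3)2, 2.1 equiv, THF, −78 °C) and hydroxylation of the lactone enolate with 2-(benzenesulfonyl)-3-phenyloxaziridine, which approaches anti to the furyl group, comes back to the route at 7.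

**Further compounds**
F1 | step 2 | (5S)-5-[4-(hydroxymethyl)furan-3-yl]-3-methyloxolan-2-one | O=C1O[C@H](c2cocc2CO)CC1C
F2 | step 7 | {4-[(1S,3R,7Z)-8-chloro-1,3-dihydroxy-3,7-dimethyl-4-oxooct-7-en-1-yl]-2,5-bis(4,4,5,5-tetramethyl-1,3,2-dioxaborolan-2-yl)furan-3-yl}methyl acetate | O[C@H](c1c(B2OC(C)(C)C(C)(C)O2)oc(B2OC(C)(C)C(C)(C)O2)c1COC(C)=O)C[C@@](C)(O)C(=O)CC/C(C)=C\Cl
F3 | step 7 | [(4S,6R,10Z)-4,6-dihydroxy-6,10-dimethyl-7-oxo-2-(4,4,5,5-tetramethyl-1,3,2-dioxaborolan-2-yl)-4,5,6,7,8,9-hexahydrocyclodeca[b]furan-3-yl]methyl acetate | O[C@H]1C[C@@](C)(O)C(=O)CC/C(C)=C\c2oc(B3OC(C)(C)C(C)(C)O3)c(COC(C)=O)c21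
F4 | step 10 | (4S,6R,10Z)-6-acetoxy-3-(acetoxymethyl)-11a-hydroxy-6,10-dimethyl-2,7-dioxo-2,4,5,6,7,8,9,11a-octahydrocyclodeca[b]furan-4-yl 2-methylprop-2-enoate | C=C(C)C(=O)O[C@H]1C[C@@](C)(OC(C)=O)C(=O)CC/C(C)=C\C2(O)OC(=O)C(COC(C)=O)=C12
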